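**Retrosynthetic overview**
- The carboxylic acid is unmasked last by oxidising a hydroxymethyl arm (CH2OH → CHO → CO2H). Before that, the (Z)-trisubstituted enoate is cut by a Still–Gennari olefination into a γ-branched aldehyde and an α-homoprenyl bis(trifluoroethyl)phosphonoacetate.
- The aldehyde comes from a primary iodide by two-carbon homologation (cyanomethyl anion, then partial reduction of the nitrile).
- The only stereocentre is set by catalytic asymmetric desymmetrisation: a lipase acetylates one of the two enantiotopic CH2OH groups of prochiral 2-[3-(furan-3-yl)propyl]propane-1,3-diol.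
- The prochiral diol comes from a malonate assembled by hydroboration and B-alkyl Suzuki coupling of diethyl allylmalonate with 3-bromofuran.
- Rings: none is formed; the furan is bought as 3-bromofuran and carried through from the first step.

Assumption: the lipase acetylates the pro-R hydroxymethyl group (empirical active-site model for primary alcohols), giving the (R)-monoacetate; the sense and ee are checked on the first run (Mosher ester, chiral HPLC).

**Step 1**
Reactants: 1 diethyl 2-(prop-2-en-1-yl)propanedioate (diethyl allylmalonate); 2 9-borabicyclo[3.3.1]nonane (9-BBN); 3 3-bromofuran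
Product: 5 diethyl 2-[3-(furan-3-yl)propyl]propanedioate, via B-alkyl-9-BBN adduct 4 (not isolated)
Conditions: 2 (1.2 equiv), THF, 0 °C → rt; then 3 (1.2 equiv), PdCl2(dppf) (3 mol %), aq. K3PO4 (3 equiv), DMF, 50 °C
Reagents that add atoms: none
Why: 9-BBN hydroborates the terminal alkene anti-Markovnikov without touching the esters, and the B-alkyl borane then undergoes B-alkyl Suzuki–Miyaura cross-coupling with the heteroaryl bromide under conditions the malonate tolerates.

**Step 2**
Reactants: 5 diethyl 2-[3-(furan-3-yl)propyl]propanedioate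
Product: 6 2-[3-(furan-3-yl)propyl]propane-1,3-diol
Conditions: LiAlH4 (2.5 equiv), THF, 0 °C → reflux; H2O, aq. NaOH work-up
Reagents that add atoms: none
Why: Hydride reduction of both esters gives the prochiral 1,3-diol with two enantiotopic CH2OH groups, the furan being inert to LiAlH4.

**Step 3**
Reactants: 6 2-[3-(furan-3-yl)propyl]propane-1,3-diol
Product: 7 [(2R)-5-(furan-3-yl)-2-(hydroxymethyl)pentyl] acetate
Conditions: lipase from Burkholderia cepacia (Amano lipase PS, immobilised), vinyl acetate (4 equiv), t-BuOMe, 25 °C, stopped at about 5–10 % diacetate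
Reagents that add atoms: vinyl acetate, CC(=O)OC=C
Why: Lipase-catalysed irreversible transesterification (enzymatic desymmetrisation) transfers acetyl to only the pro-R hydroxymethyl group, which creates the (R) stereocentre, and the small amount of over-acetylation removes the minor enantiomer as achiral diacetate (kinetic amplification).

**Step 4**
Reactants: 7 [(2R)-5-(furan-3-yl)-2-(hydroxymethyl)pentyl] acetate
Product: 8 [(2S)-5-(furan-3-yl)-2-(iodomethyl)pentyl] acetate
Conditions: PPh3 (1.3 equiv), I2 (1.3 equiv), imidazole (1.5 equiv), CH2Cl2, 0 °C, 7 added last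
Reagents that add atoms: iodine, [I][I]
Why: Garegg–Samuelsson (Appel-type) iodination displaces the alkoxyphosphonium by SN2 at the CH2 group only, so no bond to the stereocentre is touched (the descriptor changes by priority alone), and the fast, near-neutral conditions spare the acetate and outrun acyl migration.

**Step 5**
Reactants: 8 [(2S)-5-(furan-3-yl)-2-(iodomethyl)pentyl] acetate
Product: 9 (2S)-5-(furan-3-yl)-2-(iodomethyl)pentan-1-ol
Conditions: diisobutylaluminium hydride, (Me2CHCH2)2AlH (2.3 equiv), CH2Cl2, −78 °C; aq. KNaC4H4O6 (potassium sodium tartrate)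
Reagents that add atoms: none
Why: Reductive cleavage of the acetate at −78 °C frees the second arm without base, so the 3-iodo alcohol cannot close to an oxetane and the alkyl iodide is not reduced.

**Step 6**
Reactants: 9 (2S)-5-(furan-3-yl)-2-(iodomethyl)pentan-1-ol
Product: 10 tert-butyl{[(2S)-5-(furan-3-yl)-2-(iodomethyl)pentyl]oxy}dimethylsilane
Conditions: TBSCl (1.2 equiv), imidazole (2.5 equiv), CH2Cl2, 0 °C → rt
Reagents that add atoms: tert-butyl(chloro)dimethylsilane (TBSCl), CC(C)(C)[Si](C)(C)Cl
Why: Silyl ether protection masks the future carboxyl carbon as a primary TBS ether that withstands the carbanion, hydride and amide-base steps that follow.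

**Step 7**
Reactants: 10 tert-butyl{[(2S)-5-(furan-3-yl)-2-(iodomethyl)pentyl]oxy}dimethylsilane
Product: 11 (4R)-4-({[tert-butyl(dimethyl)silyl]oxy}methyl)-7-(furan-3-yl)heptanenitrile
Conditions: MeCN (4 equiv), n-BuLi (3.8 equiv), THF, −78 °C; then 10, DMPU, −78 → −20 °C
Reagents that add atoms: acetonitrile, CC#N
Why: SN2 alkylation of cyanomethyllithium (in excess to suppress dialkylation, DMPU to speed the β-branched primary iodide) adds the two carbons of the tether without involving the stereocentre.

**Step 8**
Reactants: 11 (4R)-4-({[tert-butyl(dimethyl)silyl]oxy}methyl)-7-(furan-3-yl)heptanenitrile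
Product: 12 (4R)-4-({[tert-butyl(dimethyl)silyl]oxy}methyl)-7-(furan-3-yl)heptanal
Conditions: diisobutylaluminium hydride, (Me2CHCH2)2AlH (1.3 equiv), CH2Cl2, −78 °C; then MeOH, aq. KNaC4H4O6, rt
Reagents that add atoms: water, O
Why: Partial hydride reduction of the nitrile at −78 °C followed by aqueous hydrolysis on work-up delivers the aldehyde, with the silyl ether and furan inert and the stereocentre remote from the carbonyl.

**Step 9**
Reactants: 13 methyl 2-[bis(2,2,2-trifluoroethoxy)phosphoryl]acetate; 14 5-bromo-2-methylpent-2-ene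
Product: 15 methyl 2-[bis(2,2,2-trifluoroethoxy)phosphoryl]-6-methylhept-5-enoate (racemic)
Conditions: NaH (1.05 equiv), DMF, 0 °C; then 14 (1.1 equiv), n-Bu4NI (10 mol %), rt → 50 °C
Reagents that add atoms: none
Why: C-alkylation (SN2) of the deprotonated phosphonoacetate with the homoallylic bromide under iodide catalysis gives the α-substituted olefination reagent, whose racemic, labile stereocentre is erased in the next step.

**Step 10**
Reactants: 12 (4R)-4-({[tert-butyl(dimethyl)silyl]oxy}methyl)-7-(furan-3-yl)heptanal; 15 methyl 2-[bis(2,2,2-trifluoroethoxy)phosphoryl]-6-methylhept-5-enoate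
Product: 16 methyl (2Z)-2-[(4R)-4-({[tert-butyl(dimethyl)silyl]oxy}methyl)-7-(furan-3-yl)heptylidene]-6-methylhept-5-enoate
Conditions: 15 (1.3 equiv), KN(SiMe3)2 (1.25 equiv), 18-crown-6 (4 equiv), THF, −78 °C; then 12, −78 °C, 2 h
Reagents that add atoms: none
Why: In this Still–Gennari variant of the Horner–Wadsworth–Emmons olefination the electron-poor phosphonate and crown-separated potassium ion make elimination from the kinetic adduct faster than its reversal, giving the (Z)-enoate (ester cis to the new chain) and leaving the remote stereocentre untouched.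

**Step 11**
Reactants: 16 methyl (2Z)-2-[(4R)-4-({[tert-butyl(dimethyl)silyl]oxy}methyl)-7-(furan-3-yl)heptylidene]-6-methylhept-5-enoate
Product: 17 methyl (2Z)-2-[(4R)-7-(furan-3-yl)-4-(hydroxymethyl)heptylidene]-6-methylhept-5-enoate
Conditions: Bu4NF (1.5 equiv), AcOH (1.5 equiv), THF, 0 °C → rt
Reagents that add atoms: none
Why: Fluoride-mediated desilylation buffered with acetic acid frees the primary alcohol without a free alkoxide that could add to the enoate (oxa-Michael) and without harming the furan or methyl ester.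

**Step 12**
Reactants: 17 methyl (2Z)-2-[(4R)-7-(furan-3-yl)-4-(hydroxymethyl)heptylidene]-6-methylhept-5-enoate
Product: 18 methyl (2Z)-2-[(4R)-4-formyl-7-(furan-3-yl)heptylidene]-6-methylhept-5-enoate
Conditions: Dess–Martin periodinane (1.3 equiv), pyridine (3 equiv), CH2Cl2, 0 °C → rt; used crude
Reagents that add atoms: none
Why: Dess–Martin oxidation stops at the aldehyde and is non-basic, so the now α-positioned stereocentre is not epimerised and furan, enoate and trisubstituted alkene are untouched.

**Step 13**
Reactants: 18 methyl (2Z)-2-[(4R)-4-formyl-7-(furan-3-yl)heptylidene]-6-methylhept-5-enoate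
Product: 19 (2R,5Z)-2-[3-(furan-3-yl)propyl]-6-(methoxycarbonyl)-10-methylundeca-5,9-dienoic acid
Conditions: NaClO2 (3 equiv), NaH2PO4 (3 equiv), 2-methylbut-2-ene (30 equiv), t-BuOH/H2O 4:1, 0 °C, 30–60 min
Reagents that add atoms: sodium chlorite, [Na+].[O-]Cl=O
Why: Pinnick oxidation by chlorous acid converts the aldehyde to the acid without epimerisation, while the large excess of 2-methylbut-2-ene traps hypochlorous acid before it can attack the furan or the electron-rich alkene, and the methyl ester is untouched.

**Compound list**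
1 | diethyl 2-(prop-2-en-1-yl)propanedioate (diethyl allylmalonate) | C=CCC(C(=O)OCC)C(=O)OCC | starting material
2 | 9-borabicyclo[3.3.1]nonane (9-BBN) | B1C2CCCC1CCC2 | starting material
3 | 3-bromofuran | Brc1ccoc1 | starting material
4 | diethyl 2-[3-(9-borabicyclo[3.3.1]nonan-9-yl)propyl]propanedioate | CCOC(=O)C(CCCB1C2CCCC1CCC2)C(=O)OCC | intermediate (not isolated)
5 | diethyl 2-[3-(furan-3-yl)propyl]propanedioate | CCOC(=O)C(CCCc1ccoc1)C(=O)OCC | intermediate
6 | 2-[3-(furan-3-yl)propyl]propane-1,3-diol | OCC(CO)CCCc1ccoc1 | intermediate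
7 | [(2R)-5-(furan-3-yl)-2-(hydroxymethyl)pentyl] acetate | OC[C@@H](CCCc1ccoc1)COC(C)=O | intermediate
8 | [(2S)-5-(furan-3-yl)-2-(iodomethyl)pentyl] acetate | IC[C@@H](CCCc1ccoc1)COC(C)=O | intermediate
9 | (2S)-5-(furan-3-yl)-2-(iodomethyl)pentan-1-ol | IC[C@@H](CCCc1ccoc1)CO | intermediate
10 | tert-butyl{[(2S)-5-(furan-3-yl)-2-(iodomethyl)pentyl]oxy}dimethylsilane | IC[C@@H](CCCc1ccoc1)CO[Si](C)(C)C(C)(C)C | intermediate
11 | (4R)-4-({[tert-butyl(dimethyl)silyl]oxy}methyl)-7-(furan-3-yl)heptanenitrile | N#CCC[C@@H](CCCc1ccoc1)CO[Si](C)(C)C(C)(C)C | intermediate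
12 | (4R)-4-({[tert-butyl(dimethyl)silyl]oxy}methyl)-7-(furan-3-yl)heptanal | O=CCC[C@@H](CCCc1ccoc1)CO[Si](C)(C)C(C)(C)C | intermediate
13 | methyl 2-[bis(2,2,2-trifluoroethoxy)phosphoryl]acetate | COC(=O)CP(=O)(OCC(F)(F)F)OCC(F)(F)F | starting material
14 | 5-bromo-2-methylpent-2-ene | CC(C)=CCCBr | starting material
15 | methyl 2-[bis(2,2,2-trifluoroethoxy)phosphoryl]-6-methylhept-5-enoate (racemic) | COC(=O)C(CCC=C(C)C)P(=O)(OCC(F)(F)F)OCC(F)(F)F | intermediate
16 | methyl (2Z)-2-[(4R)-4-({[tert-butyl(dimethyl)silyl]oxy}methyl)-7-(furan-3-yl)heptylidene]-6-methylhept-5-enoate | COC(=O)/C(=C\CC[C@@H](CCCc1ccoc1)CO[Si](C)(C)C(C)(C)C)CCC=C(C)C | intermediate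
17 | methyl (2Z)-2-[(4R)-7-(furan-3-yl)-4-(hydroxymethyl)heptylidene]-6-methylhept-5-enoate | COC(=O)/C(=C\CC[C@@H](CCCc1ccoc1)CO)CCC=C(C)C | intermediate
18 | methyl (2Z)-2-[(4R)-4-formyl-7-(furan-3-yl)heptylidene]-6-methylhept-5-enoate | COC(=O)/C(=C\CC[C@@H](CCCc1ccoc1)C=O)CCC=C(C)C | intermediate
19 | (2R,5Z)-2-[3-(furan-3-yl)propyl]-6-(methoxycarbonyl)-10-methylundeca-5,9-dienoic acid | COC(=O)/C(=C\CC[C@@H](CCCc1ccoc1)C(=O)O)CCC=C(C)C | target

**Step count**
Total: 13 steps. Longest linear sequence: 12 steps (steps 1–8 and 10–13, from diethyl allylmalonate); step 9 is a one-step side branch.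

**Three steps most likely to fail**

Step 3 (lipase desymmetrisation). The risk is modest ee with a flexible alkyl substituent, or erosion by acyl migration before step 4. The fallback sets out from 6 and comes back at 10.
- Both hydroxyls are acetylated (Ac2O, pyridine, 4-(dimethylamino)pyridine) to 2-[3-(furan-3-yl)propyl]propane-1,3-diyl diacetate F1.
- The same lipase is run in the hydrolytic direction (pH 7 phosphate buffer, 10 % acetone, pH-stat). It removes the acetate from the hydroxymethyl group it would otherwise have acylated and gives [(2S)-5-(furan-3-yl)-2-(hydroxymethyl)pentyl] acetate F2, the mirror image of 7, with the free OH on the arm that will become CO2H.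
- Silylation (TBSCl, imidazole) gives [(2R)-2-({[tert-butyl(dimethyl)silyl]oxy}methyl)-5-(furan-3-yl)pentyl] acetate F3.
- Methanolysis (K2CO3, MeOH, 0 °C) gives (2R)-2-({[tert-butyl(dimethyl)silyl]oxy}methyl)-5-(furan-3-yl)pentan-1-ol F4.
- Iodination (PPh3, iodine, imidazole) gives 10.
- If the enzyme shows the opposite topicity to the one assumed, hydrolysis of F1 gives 7 itself and the main line is rejoined there.

Step 7 (cyanomethyl alkylation). The risk is slow SN2 at the β-branched iodide, with E2 elimination and dialkylation competing. The fallback sets out from 10 and comes back at 12.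
- 10 is alkylated with the soft nucleophile NaCH(CO2Me)2 (from NaH and dimethyl malonate, DMF, 60 °C) to dimethyl 2-[(2R)-2-({[tert-butyl(dimethyl)silyl]oxy}methyl)-5-(furan-3-yl)pentyl]propanedioate F5.
- Krapcho demethoxycarbonylation (LiCl, wet DMSO, 140 °C) gives methyl (4R)-4-({[tert-butyl(dimethyl)silyl]oxy}methyl)-7-(furan-3-yl)heptanoate F6.
- Reduction with diisobutylaluminium hydride, (Me2CHCH2)2AlH (1.05 equiv, CH2Cl2, −78 °C), stops at aldehyde 12.

Step 13 (chlorite oxidation beside a 3-alkylfuran). The risk is oxidative opening or chlorination of the furan if scavenging is incomplete. The fallback sets out from 17 and comes back at 19. It drops the aldehyde/chlorite sequence and oxidises the primary alcohol in one operation with catalytic 2,2,6,6-tetramethylpiperidine-1-oxyl (TEMPO) and PhI(OAc)2 (2.2 equiv) in MeCN/pH 7 phosphate buffer. The oxoammonium ion oxidises the alcohol and then the aldehyde hydrate, no hypochlorous acid is formed, the medium is non-basic, and no new isolated compound arises.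

**Further compounds**
F1 | step 3 | 2-[3-(furan-3-yl)propyl]propane-1,3-diyl diacetate | CC(=O)OCC(COC(C)=O)CCCc1ccoc1
F2 | step 3 | [(2S)-5-(furan-3-yl)-2-(hydroxymethyl)pentyl] acetate | CC(=O)OC[C@@H](CCCc1ccoc1)CO
F3 | step 3 | [(2R)-2-({[tert-butyl(dimethyl)silyl]oxy}methyl)-5-(furan-3-yl)pentyl] acetate | CC(=O)OC[C@@H](CCCc1ccoc1)CO[Si](C)(C)C(C)(C)C
F4 | step 3 | (2R)-2-({[tert-butyl(dimethyl)silyl]oxy}methyl)-5-(furan-3-yl)pentan-1-ol | OC[C@@H](CCCc1ccoc1)CO[Si](C)(C)C(C)(C)C
F5 | step 7 | dimethyl 2-[(2R)-2-({[tert-butyl(dimethyl)silyl]oxy}methyl)-5-(furan-3-yl)pentyl]propanedioate | COC(=O)C(C[C@@H](CCCc1ccoc1)CO[Si](C)(C)C(C)(C)C)C(=O)OC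
F6 | step 7 | methyl (4R)-4-({[tert-butyl(dimethyl)silyl]oxy}methyl)-7-(furan-3-yl)heptanoate | COC(=O)CC[C@@H](CCCc1ccoc1)CO[Si](C)(C)C(C)(C)C
F0 | step 13 | none | none
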